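## Retrosynthetic overview

- Last step (key): all four aryl C–O bonds are made in one operation from the corresponding tetra(aryl chloride) by Pd-catalysed hydroxide coupling (C–Cl to C–OH, four times).
- The tetrachloride is cut at both aryl–CH2 bonds: a C14 α,ω-diene (double terminal hydroboration) plus two 3,5-dichlorophenyl bromide units, joined by a B-alkyl Suzuki–Miyaura coupling that reacts at C–Br and leaves C–Cl alone.
- Rings: no ring is formed in the route; both benzene rings are bought as the dichloroaryl bromide, and the chain is bought as the diene.

Assumption: the target SMILES contains no stereocentre (achiral, C26H38O4), so no stereocontrol is needed; the route has only two steps, so the risk ranking at the end covers both of them and not three.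

## Route

Step 1
Reactants: 1 tetradeca-1,13-diene; 2 9-borabicyclo[3.3.1]nonane (9-BBN-H, 2.2 equiv); 3 1-bromo-3,5-dichlorobenzene (2.3 equiv)
Product: 5 1,14-bis(3,5-dichlorophenyl)tetradecane, via bis-9-BBN alkylborane 4 (not isolated)
Conditions: 1 + 2, THF, 0 °C to rt, 4 h; then 3, PdCl2(dppf)·CH2Cl2 (5 mol%), 3 M aq NaOH (6 equiv), 65 °C, 14 h
Reagents that add atoms: none
Why: Anti-Markovnikov hydroboration with 9-BBN puts boron on both terminal carbons, and the B-alkyl Suzuki–Miyaura coupling with Pd/dppf inserts only into the C–Br bond of 3 (C–Br reacts far faster than C–Cl with this catalyst at 65 °C), so the four chlorides survive; no stereocentre is formed.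

Step 2
Reactants: 5 1,14-bis(3,5-dichlorophenyl)tetradecane
Product: 7 bisnorstriatol, via tetrapotassium tetraphenoxide 6 (not isolated)
Conditions: t-BuBrettPhos Pd G3 (8 mol%, 2 mol% per C–Cl), t-BuBrettPhos (8 mol%), KOH (12 equiv), degassed 1,4-dioxane/H2O 2:1 (0.05 M), 100 °C, 18 h; then 2 M HCl to pH 2, 0 °C
Reagents that add atoms: potassium hydroxide, [K+].[OH-]
Why: Proposed new method: an exhaustive four-fold Pd(0)/t-BuBrettPhos hydroxide cross-coupling that turns both C–Cl bonds of each 1,3-dichloroarene into C–OH in one operation (resorcinol formation from an unactivated 1,3-dichloroarene, here four C–O bonds at once, has to my knowledge not been shown); each cycle is oxidative addition of L·Pd(0) into Ar–Cl, Cl/OH exchange at Pd(II) and C–O reductive elimination forced by the bulky biaryl phosphine; the phenoxide formed first sits meta to the remaining C–Cl and cannot donate by resonance to that carbon, so the second oxidative addition stays feasible, while the large excess of hydroxide in the water-rich, dilute medium outcompetes the phenoxide at Pd and suppresses diaryl ether oligomers; closest known reaction type: Pd/biarylphosphine-catalysed mono-hydroxylation of aryl chlorides with KOH (Buchwald–Hartwig-type C–O coupling); no stereocentre is formed.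

## Compound list

1 | tetradeca-1,13-diene | C=CCCCCCCCCCCCC=C | starting material
2 | 9-borabicyclo[3.3.1]nonane (9-BBN-H, commercial 0.5 M THF solution) | B1C2CCCC1CCC2 | starting material
3 | 1-bromo-3,5-dichlorobenzene | Clc1cc(Cl)cc(Br)c1 | starting material
4 | 1,14-bis(9-borabicyclo[3.3.1]nonan-9-yl)tetradecane (bis-9-BBN alkylborane, not isolated) | B1(C2CCCC1CCC2)CCCCCCCCCCCCCCB1C2CCCC1CCC2 | intermediate
5 | 1,14-bis(3,5-dichlorophenyl)tetradecane | Clc1cc(Cl)cc(CCCCCCCCCCCCCCc2cc(Cl)cc(Cl)c2)c1 | intermediate
6 | tetrapotassium tetraphenoxide of 7 (not isolated) | [K+].[K+].[K+].[K+].[O-]c1cc([O-])cc(CCCCCCCCCCCCCCc2cc([O-])cc([O-])c2)c1 | intermediate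
7 | bisnorstriatol, 5,5'-(tetradecane-1,14-diyl)bis(benzene-1,3-diol) | Oc1cc(O)cc(CCCCCCCCCCCCCCc2cc(O)cc(O)c2)c1 | target

## Step count and risks

Total step count: 2. Longest linear sequence: 2 steps (1 to 5 to 7).

Steps most likely to fail (only two steps exist; both are ranked):

1. Step 2, the proposed new step. The risks are incomplete exchange (chlorophenol mixtures), diaryl ether oligomers from phenoxide attack at Pd, hydrodechlorination, and air oxidation of the resorcinolate. The fallback uses known chemistry, sets out from 5 and comes back at 7. Compound 5 undergoes four-fold Miyaura borylation (B2pin2, Pd2(dba)3/XPhos, KOAc, 1,4-dioxane, 110 °C) to give 1,14-bis[3,5-bis(4,4,5,5-tetramethyl-1,3,2-dioxaborolan-2-yl)phenyl]tetradecane F1, a neutral compound that can be chromatographed. Oxidation of the four C–B bonds (NaBO3·4H2O, THF/H2O, rt) then gives 7. The C–O bonds are here made by 1,2-migration from boron to oxygen and not by reductive elimination at Pd, so no phenoxide is present during the metal-catalysed stage.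

2. Step 1. The risks are protodeboronation or β-hydride elimination giving mono-arylated or alkene by-products, and minor coupling at C–Cl giving oligomers. The fallback sets out from 3 and comes back at 5. Compound 3 is converted with Mg turnings and LiCl in THF at rt (insertion into C–Br only) into (3,5-dichlorophenyl)magnesium bromide F2. This is coupled twice with commercial 1,14-dibromotetradecane (BrCCCCCCCCCCCCCCBr, 0.45 equiv) under iron catalysis (FeCl3 5 mol%, TMEDA, THF, 0 °C, slow addition; Kumada-type sp2–sp3 coupling) to give 5. The polarity is reversed relative to step 1: an aryl nucleophile meets an alkyl electrophile, with no boron and no palladium.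

Further compounds
F1 | step 2 | 1,14-bis[3,5-bis(4,4,5,5-tetramethyl-1,3,2-dioxaborolan-2-yl)phenyl]tetradecane | CC1(C)C(C)(C)OB(O1)c1cc(CCCCCCCCCCCCCCc2cc(cc(c2)B2OC(C)(C)C(C)(C)O2)B2OC(C)(C)C(C)(C)O2)cc(c1)B1OC(C)(C)C(C)(C)O1
F2 | step 1 | (3,5-dichlorophenyl)magnesium bromide | Br[Mg]c1cc(Cl)cc(Cl)c1
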